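**Plan**
1. Retrosynthesis: the C14=C15 enol ether and the 20-acetate are taken back to a spiro γ-lactone and a C20 aldehyde. Ring B is then cut at C9–C10, because O–C9–C10–C20–O is an aldol-type 1,3-dioxygen array: C9 (fully substituted, bearing the oxolane oxygen) is a latent oxocarbenium ion and C10 is the α-carbon of a C20 aldehyde.
2. The open (9,10-seco) precursor is cut at C11–C12 (acetylide + 2,2-disubstituted epoxide), C8–C9 (conjugate alkynylation), C6–C7 (Weinreb ketone synthesis) and across ring A (Diels–Alder).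
3. Forward order of rings: ring A (Diels–Alder), 19,6-lactone (reductive lactonisation), spiro lactone ring that later becomes the dihydrofuran (lactonisation), oxolane (gold ketalisation), ring B last (C9–C10). After that only functional groups change.
4. Stereochemistry: C5 and the absolute series from a copper–bis(oxazoline) Diels–Alder; C4 by enolate methylation anti to the C5 and C10 substituents; C8 from a rhodium–bisphosphine alkynylation; C6 by hydride delivery to the convex face of a bicyclic cation; C13 from a Sharpless epoxidation; C9 and C10 in the ring B closure.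

Key step: step 20

Remark on names: positions carry the labdane numbers of the target (ring A = C1–C5 and C10; ring B = C5–C10; C19 = lactone carbonyl on C4; C18 = methyl on C4; C20 on C10; C17 = methyl on C8; side chain C11–C16). α and β refer to the usual drawing with C20 β and H-5 α.
Remark on mixtures: 27–32 are carried as C9 epimers, 31 as an enol-ether E/Z mixture, 36 and 37 as C15 epimers; none of these centres survives.
Assumption: the sense of induction of the copper–bis(oxazoline) catalyst follows its square-planar chelate model and that of the rhodium catalyst is taken by analogy with simple (E)-enones; if either proves opposite, the antipodal ligand is used.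

**Step 1**
Reactants: 1 (2E)-penta-2,4-dienoic acid
Product: 2 (2E)-penta-2,4-dien-1-ol
Conditions: LiAlH4, Et2O, 0 °C
Reagents that add atoms: none
Why: Hydride reduction of the carboxylic acid should give the primary dienol without touching the diene.

**Step 2**
Reactants: 2 (2E)-penta-2,4-dien-1-ol
Product: 3 tert-butyl[(2E)-penta-2,4-dien-1-yloxy]diphenylsilane
Conditions: t-BuPh2SiCl, imidazole, CH2Cl2, 0 °C → rt
Reagents that add atoms: tert-butyl(chloro)diphenylsilane, CC(C)(C)[Si](Cl)(c1ccccc1)c1ccccc1
Why: Silyl ether protection; this bulky silyl ether is chosen because it should survive the later trifluoroacetic acid, organolithium and silver fluoride steps.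

**Step 3**
Reactants: 4 (2E)-4-tert-butoxy-4-oxobut-2-enoic acid (mono-tert-butyl fumarate); 5 1,3-oxazolidin-2-one
Product: 7 tert-butyl (2E)-4-oxo-4-(2-oxo-1,3-oxazolidin-3-yl)but-2-enoate, via mixed pivalic anhydride 6 (not isolated)
Conditions: t-BuCOCl, Et3N, THF, −20 °C; then 5, LiCl, −20 °C → rt
Reagents that add atoms: none
Why: N-acylation of the oxazolidinone through the mixed pivalic anhydride gives the two-point-binding dienophile.

**Step 4**
Reactants: 3 tert-butyl[(2E)-penta-2,4-dien-1-yloxy]diphenylsilane; 7 tert-butyl (2E)-4-oxo-4-(2-oxo-1,3-oxazolidin-3-yl)but-2-enoate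
Product: 8 Diels–Alder adduct (cyclohex-3-ene; 4α-CO2tBu; 5β-acyloxazolidinone with H-5 α; 10β-CH2OSi)
Conditions: [Cu{(S,S)-t-Bu-box}](SbF6)2 (10 mol %; t-Bu-box = 2,2'-(propane-2,2-diyl)bis(4-tert-butyl-4,5-dihydro-1,3-oxazole)), CH2Cl2, 0 °C → rt
Reagents that add atoms: none
Why: Enantioselective Diels–Alder reaction on the chelated s-cis imide bound to divalent copper: the diene should add endo to the imide on its open face, with its substituted terminus bonding to the carbon α to the imide, which sets C5 (absolute), C10 (cis to the imide) and a provisional trans C4.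

**Step 5**
Reactants: 8 Diels–Alder adduct
Product: 9 saturated imide (cyclohexane analogue of 8; same configuration)
Conditions: H2 (1 atm), Pd/C, EtOAc, rt
Reagents that add atoms: none
Why: Heterogeneous hydrogenation of the only C=C bond (C1=C2), which would otherwise interfere with the later acid and gold steps.

**Step 6**
Reactants: 9 saturated imide
Product: 10 Weinreb amide (4α-CO2tBu; 5β-C(O)N(OMe)Me; 10β-CH2OSi)
Conditions: MeNH(OMe)·HCl, AlMe3, CH2Cl2, −10 → 0 °C
Reagents that add atoms: N,O-dimethylhydroxylamine hydrochloride, CNOC.Cl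
Why: Aluminium-amide transamidation of the N-acyl oxazolidinone (Weinreb amide formation); the hindered tert-butyl ester should not react.

**Step 7**
Reactants: 10 Weinreb amide
Product: 12 methylated Weinreb amide (quaternary C4 with 4α-CH3 and 4β-CO2tBu), via potassium enolate 11 (not isolated)
Conditions: KN(SiMe3)2, THF, −78 °C; MeI, −78 → −40 °C
Reagents that add atoms: iodomethane, CI
Why: Ester enolate alkylation: the more acidic and less hindered ester α-H at C4 is removed, and MeI should enter anti to the C5 acyl group and the axial C10 silyloxymethyl group, leaving the ester cis to the C5 acyl group as the target requires.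

**Step 8**
Reactants: 12 methylated Weinreb amide
Product: 13 (E)-enone (C5 bears a (2E)-but-2-enoyl group; C6 ketone)
Conditions: (E)-1-bromoprop-1-ene, t-BuLi, Et2O, −78 °C; then 12, THF, −78 → 0 °C; cold aq. NH4Cl
Reagents that add atoms: (E)-1-bromoprop-1-ene, C/C=C/Br
Why: Weinreb ketone synthesis with a configurationally stable alkenyllithium; the chelated tetrahedral adduct prevents over-addition and the ester on quaternary C4 is shielded.

**Step 9**
Reactants: 13 (E)-enone
Product: 14 alkynyl ketone (C6 ketone; (8R)-methyl; C9≡C11–Si(i-Pr)3)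
Conditions: [Rh(OAc)(C2H4)2]2 (2.5 mol %), (S)-DTBM-SEGPHOS (6 mol %), ethynyltri(propan-2-yl)silane, 1,4-dioxane, 80 °C
Reagents that add atoms: ethynyltri(propan-2-yl)silane, CC(C)[Si](C#C)(C(C)C)C(C)C
Why: Rhodium-catalysed asymmetric conjugate alkynylation of the enone should set C8 under ligand control; the bulky silylacetylene suppresses alkyne dimerisation.

**Step 10**
Reactants: 14 alkynyl ketone
Product: 16 silyl alkyne lactone (cis-fused 19,6β-olide; H-5 and H-6 α), via keto acid 15 (not isolated)
Conditions: CF3CO2H/CH2Cl2 (1:4), 0 °C → rt; then Et3SiH, rt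
Reagents that add atoms: none
Why: Acidolysis of the tert-butyl ester gives the cis γ-keto acid, and ionic hydrogenation of its cyclic acyloxycarbenium ion (reductive lactonisation) should deliver hydride to C6 on the convex face, anti to ring A and the C10 substituent, setting H-6 cis to H-5.

**Step 11**
Reactants: 16 silyl alkyne lactone
Product: 18 terminal alkyne lactone, via silver acetylide 17 (not isolated)
Conditions: AgF, MeOH, rt, dark; then 1 M HCl
Reagents that add atoms: none
Why: Silver-fluoride cleavage of the alkynyl C–Si bond through the silver acetylide, a protocol selective for alkynylsilanes over silyl ethers.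

**Step 12**
Reactants: 19 4-methoxy-2-methylidene-4-oxobutanoic acid (4-methyl hydrogen itaconate)
Product: 20 methyl 3-(hydroxymethyl)but-3-enoate
Conditions: BH3·SMe2, THF, −10 → 0 °C; MeOH
Reagents that add atoms: none
Why: Borane reduces the free carboxylic acid much faster than the ester or the electron-poor alkene (chemoselective acid reduction).

**Step 13**
Reactants: 20 methyl 3-(hydroxymethyl)but-3-enoate
Product: 21 methyl [(2R)-2-(hydroxymethyl)oxiran-2-yl]acetate
Conditions: Ti(OiPr)4 (10 mol %), D-(−)-diethyl tartrate (12 mol %), t-BuOOH, 4 Å molecular sieves, CH2Cl2, −20 °C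
Reagents that add atoms: tert-butyl hydroperoxide, CC(C)(C)OO
Why: Sharpless asymmetric epoxidation of the 2-substituted allylic alcohol; the D-tartrate ligand should deliver oxygen to the face that gives the (R)-epoxy alcohol, whose quaternary carbon becomes C13.

**Step 14**
Reactants: 21 methyl [(2R)-2-(hydroxymethyl)oxiran-2-yl]acetate
Product: 22 methyl [(2S)-2-{[(triethylsilyl)oxy]methyl}oxiran-2-yl]acetate
Conditions: Et3SiCl, imidazole, CH2Cl2, 0 °C
Reagents that add atoms: chlorotriethylsilane, CC[Si](Cl)(CC)CC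
Why: Silylation of the primary alcohol, so that no alkoxide is present in the coupling and the epoxide cannot migrate.

**Step 15**
Reactants: 18 terminal alkyne lactone; 22 methyl [(2S)-2-{[(triethylsilyl)oxy]methyl}oxiran-2-yl]acetate
Product: 25 hydroxy lactone alkynol (C11 bonded to the CH2 of a (3-hydroxy-5-oxooxolan-3-yl)methyl group; C13 as in the target), via lithium acetylide 23 (not isolated), via silyl ether ester 24 (not isolated)
Conditions: n-BuLi, THF, −78 °C; BF3·OEt2; 22, −78 °C; work-up; then TsOH·H2O (cat.), CH2Cl2/MeOH (20:1), rt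
Reagents that add atoms: none
Why: BF3-promoted opening of the 2,2-disubstituted epoxide by the lithium acetylide at its CH2 carbon forms C11–C12 without touching C13, and the acid stage removes the triethylsilyl group so that the γ-hydroxy ester lactonises and closes the spiro lactone ring.

**Step 16**
Reactants: 25 hydroxy lactone alkynol
Product: 27 silyl ether ketal (9-methoxy-9,13-epoxy-9,10-seco compound; oxolane ring closed), via dihydrofuran enol ether 26 (not isolated)
Conditions: Ph3PAuCl (2 mol %), AgOTf (2 mol %), pyridinium p-toluenesulfonate (10 mol %), MeOH/CH2Cl2, rt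
Reagents that add atoms: methanol, CO
Why: Monovalent-gold-catalysed 5-endo-dig cycloisomerisation of the homopropargylic alcohol, followed by Markovnikov addition of methanol to the enol ether, should close the oxolane as its C9 methyl ketal.

**Step 17**
Reactants: 27 silyl ether ketal
Product: 28 alcohol ketal (20-hydroxy)
Conditions: Bu4NF, AcOH, THF, 0 °C → rt
Reagents that add atoms: none
Why: Fluoride desilylation, buffered with acetic acid so that no free alkoxide can attack the neighbouring lactone or the β-alkoxy lactone.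

**Step 18**
Reactants: 28 alcohol ketal
Product: 29 aldehyde ketal (20-oxo)
Conditions: Dess–Martin periodinane, NaHCO3, CH2Cl2, 0 °C → rt
Reagents that add atoms: none
Why: Dess–Martin oxidation of the primary alcohol under buffered conditions that spare the ketal; C10 becomes epimerisable, which does not matter because it turns trigonal in the next step.

**Step 19**
Reactants: 29 aldehyde ketal
Product: 31 enol silane (C10=C20–OSiMe3), via lithium enolate 30 (not isolated)
Conditions: LiN(SiMe3)2, Me3SiCl (premixed), THF, −78 °C; non-aqueous work-up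
Reagents that add atoms: chlorotrimethylsilane, C[Si](C)(C)Cl
Why: Kinetic deprotonation of the most acidic C–H (aldehyde α) with internal silyl quench gives the enol silane without any Lewis acid; the enolate oxygen should sit syn to C1, the side of lower allylic strain.

**Step 20**
Reactants: 31 enol silane
Product: 33 pentacyclic aldehyde ((13R)-20-oxo-9α,13-epoxylabdane-19,6β:15,16-diolide), via oxocarbenium triflate 32 (not isolated)
Conditions: Me3SiOTf (0.3 equiv), 2,6-di-tert-butyl-4-methylpyridine, CH2Cl2 (0.005 M), −78 °C; aq. NaHCO3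
Reagents that add atoms: none
Why: Me3SiOTf ionises the C9 methoxy ketal to the five-membered oxocarbenium ion 32, the tethered enol silane attacks it through C10, and silyl transfer to methoxide releases the C20 aldehyde and regenerates the promoter, so the C9–C10 bond between two fully substituted carbons forms in one event. The closest known reaction type is the Mukaiyama addition of silyl enol ethers to ketal-derived oxocarbenium ions, here intramolecular. Ring B (C5–C6–C7–C8–C9–C10) is the only ring closed, in a 6-(enolexo)-exo-trig mode with both the C10=C20 and the C9=O+ bonds exocyclic to it. C10 is controlled by ring A, which the cis-fused 19,6-lactone holds in the chair with C19 axial on the β face: the chain on equatorial C6 reaches only the α (equatorial) lobe of C10, which places C20 axial β and gives the trans ring fusion. C9 is controlled by a chair transition state with the C8 methyl equatorial and the C9=O+ bond antiperiplanar to the C10=C20 bond, which puts the ring oxygen axial (α, anti to C20) and C11 equatorial. The step needs C–C bond formation to outrun proton loss from 32 (which would scramble C8) and intermolecular reaction, secured by low temperature, high dilution and the hindered base; it also needs the C13–O bond to survive a cation at C9, secured by keeping C14–C15 as a saturated lactone until afterwards.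

**Step 21**
Reactants: 33 pentacyclic aldehyde
Product: 34 pentacyclic alcohol (20-hydroxy)
Conditions: NaBH4, MeOH/THF, −20 → 0 °C
Reagents that add atoms: none
Why: Chemoselective borohydride reduction of the aldehyde; both lactones should be inert at this temperature.

**Step 22**
Reactants: 34 pentacyclic alcohol
Product: 35 acetate lactone ((13R)-20-acetoxy-9α,13-epoxylabdane-19,6β:15,16-diolide)
Conditions: Ac2O, pyridine, 4-(dimethylamino)pyridine (cat.), CH2Cl2, rt
Reagents that add atoms: acetic anhydride, CC(=O)OC(C)=O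
Why: Acylation of the neopentyl primary alcohol installs the acetate of the target.

**Step 23**
Reactants: 35 acetate lactone
Product: 36 lactol (15-hydroxy-15,16-epoxy compound)
Conditions: disiamylborane (from BH3·SMe2 and 2-methylbut-2-ene), THF, 0 °C → rt; H2O
Reagents that add atoms: none
Why: Disiamylborane reduces an unhindered γ-lactone to the lactol but not an acetate, and its bulk should spare the 19,6-lactone flanked by quaternary C4.

**Step 24**
Reactants: 36 lactol
Product: 38 CNP0218619.1 ((13R)-20-acetoxy-9α,13:15,16-diepoxylabd-14-en-19,6β-olide), via anomeric mesylate 37 (not isolated)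
Conditions: MeSO2Cl, Et3N (excess), CH2Cl2, −40 °C → rt; Et3N-deactivated silica
Reagents that add atoms: none
Why: Mesylation of the lactol and amine-induced elimination give the 2,3-dihydrofuran; C13 has no hydrogen, so only C14 can be deprotonated, and the basic medium protects the acid-labile allylic C13–O bond.

**Compound list**
1 | (2E)-penta-2,4-dienoic acid | OC(=O)/C=C/C=C | starting material
2 | (2E)-penta-2,4-dien-1-ol | OC/C=C/C=C | intermediate
3 | tert-butyl[(2E)-penta-2,4-dien-1-yloxy]diphenylsilane | CC(C)(C)[Si](c1ccccc1)(c1ccccc1)OC/C=C/C=C | intermediate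
4 | (2E)-4-tert-butoxy-4-oxobut-2-enoic acid (mono-tert-butyl fumarate) | CC(C)(C)OC(=O)/C=C/C(=O)O | starting material
5 | 1,3-oxazolidin-2-one | O=C1NCCO1 | starting material
6 | mixed pivalic anhydride of 4 | CC(C)(C)OC(=O)/C=C/C(=O)OC(=O)C(C)(C)C | intermediate
7 | tert-butyl (2E)-4-oxo-4-(2-oxo-1,3-oxazolidin-3-yl)but-2-enoate | CC(C)(C)OC(=O)/C=C/C(=O)N1CCOC1=O | intermediate
8 | Diels–Alder adduct: tert-butyl 5-{[tert-butyl(diphenyl)silyl]oxymethyl}-6-(2-oxo-1,3-oxazolidine-3-carbonyl)cyclohex-3-ene-1-carboxylate (4α-ester; 5β-acyl; 10β-silyloxymethyl) | CC(C)(C)[Si](c1ccccc1)(c1ccccc1)OC[C@@H]1C=CC[C@@H](C(=O)OC(C)(C)C)[C@@H]1C(=O)N1CCOC1=O | intermediate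
9 | saturated imide: cyclohexane analogue of 8 | CC(C)(C)[Si](c1ccccc1)(c1ccccc1)OC[C@@H]1CCC[C@@H](C(=O)OC(C)(C)C)[C@@H]1C(=O)N1CCOC1=O | intermediate
10 | Weinreb amide: tert-butyl 3-{[tert-butyl(diphenyl)silyl]oxymethyl}-2-[methoxy(methyl)carbamoyl]cyclohexane-1-carboxylate (4α-ester; 5β-amide; 10β-silyloxymethyl) | CC(C)(C)[Si](c1ccccc1)(c1ccccc1)OC[C@@H]1CCC[C@@H](C(=O)OC(C)(C)C)[C@@H]1C(=O)N(C)OC | intermediate
11 | potassium ester enolate of 10 (C4 trigonal) | CC(C)(C)[Si](c1ccccc1)(c1ccccc1)OC[C@@H]1CCCC(=C([O-])OC(C)(C)C)[C@@H]1C(=O)N(C)OC.[K+] | intermediate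
12 | methylated Weinreb amide (4α-methyl; 4β-CO2tBu; 5β-amide; 10β-silyloxymethyl) | CC(C)(C)[Si](c1ccccc1)(c1ccccc1)OC[C@@H]1CCC[C@](C)(C(=O)OC(C)(C)C)[C@@H]1C(=O)N(C)OC | intermediate
13 | (E)-enone: as 12 with a (2E)-but-2-enoyl group at C5 | CC(C)(C)[Si](c1ccccc1)(c1ccccc1)OC[C@@H]1CCC[C@](C)(C(=O)OC(C)(C)C)[C@@H]1C(=O)/C=C/C | intermediate
14 | alkynyl ketone: as 12 with a (3R)-3-methyl-5-[tri(propan-2-yl)silyl]pent-4-ynoyl group at C5 (C8 R) | CC(C)(C)[Si](c1ccccc1)(c1ccccc1)OC[C@@H]1CCC[C@](C)(C(=O)OC(C)(C)C)[C@@H]1C(=O)C[C@@H](C)C#C[Si](C(C)C)(C(C)C)C(C)C | intermediate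
15 | keto acid: 19-carboxylic acid of 14 | CC(C)(C)[Si](c1ccccc1)(c1ccccc1)OC[C@@H]1CCC[C@](C)(C(=O)O)[C@@H]1C(=O)C[C@@H](C)C#C[Si](C(C)C)(C(C)C)C(C)C | intermediate
16 | silyl alkyne lactone: cis-fused 19,6β-olide (7a-methylhexahydro-2-benzofuran-1(3H)-one; H-5 and H-6 α) with the (2R)-2-methyl-4-[tri(propan-2-yl)silyl]but-3-yn-1-yl chain on C6 and β-CH2OSi(t-Bu)Ph2 on C10 | CC(C)(C)[Si](c1ccccc1)(c1ccccc1)OC[C@@H]1CCC[C@]2(C)C(=O)O[C@H](C[C@@H](C)C#C[Si](C(C)C)(C(C)C)C(C)C)[C@H]12 | intermediate
17 | silver acetylide of 18 | CC(C)(C)[Si](c1ccccc1)(c1ccccc1)OC[C@@H]1CCC[C@]2(C)C(=O)O[C@H](C[C@@H](C)C#C[Ag])[C@H]12 | intermediate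
18 | terminal alkyne lactone: as 16 with C9≡C11–H | CC(C)(C)[Si](c1ccccc1)(c1ccccc1)OC[C@@H]1CCC[C@]2(C)C(=O)O[C@H](C[C@@H](C)C#C)[C@H]12 | intermediate
19 | 4-methoxy-2-methylidene-4-oxobutanoic acid (4-methyl hydrogen itaconate) | C=C(CC(=O)OC)C(=O)O | starting material
20 | methyl 3-(hydroxymethyl)but-3-enoate | C=C(CO)CC(=O)OC | intermediate
21 | methyl [(2R)-2-(hydroxymethyl)oxiran-2-yl]acetate | COC(=O)C[C@]1(CO1)CO | intermediate
22 | methyl [(2S)-2-{[(triethylsilyl)oxy]methyl}oxiran-2-yl]acetate | COC(=O)C[C@]1(CO1)CO[Si](CC)(CC)CC | intermediate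
23 | lithium acetylide of 18 | CC(C)(C)[Si](c1ccccc1)(c1ccccc1)OC[C@@H]1CCC[C@]2(C)C(=O)O[C@H](C[C@@H](C)C#C[Li])[C@H]12 | intermediate
24 | silyl ether ester: as 18 with C11 bonded to CH2–C13(OH)(CH2CO2Me)(CH2OSiEt3), C13 as in the target | CC(C)(C)[Si](c1ccccc1)(c1ccccc1)OC[C@@H]1CCC[C@]2(C)C(=O)O[C@H](C[C@@H](C)C#CC[C@@](O)(CC(=O)OC)CO[Si](CC)(CC)CC)[C@H]12 | intermediate
25 | hydroxy lactone alkynol: as 18 with C11 bonded to the CH2 of a (3-hydroxy-5-oxooxolan-3-yl)methyl group (13-hydroxy-15,16-olide) | CC(C)(C)[Si](c1ccccc1)(c1ccccc1)OC[C@@H]1CCC[C@]2(C)C(=O)O[C@H](C[C@@H](C)C#CC[C@@]3(O)CC(=O)OC3)[C@H]12 | intermediate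
26 | dihydrofuran enol ether (9,13-epoxy with C9=C11) | CC(C)(C)[Si](c1ccccc1)(c1ccccc1)OC[C@@H]1CCC[C@]2(C)C(=O)O[C@H](C[C@@H](C)C3=CC[C@]4(CC(=O)OC4)O3)[C@H]12 | intermediate
27 | silyl ether ketal: (13R)-20-[tert-butyl(diphenyl)silyl]oxy-9-methoxy-9,13-epoxy-9,10-secolabdane-19,6β:15,16-diolide (C9 epimers; C10 β-CH2OSi) | CC(C)(C)[Si](c1ccccc1)(c1ccccc1)OC[C@@H]1CCC[C@]2(C)C(=O)O[C@H](C[C@@H](C)C3(OC)CC[C@]4(CC(=O)OC4)O3)[C@H]12 | intermediate
28 | alcohol ketal: 20-hydroxy analogue of 27 | OC[C@@H]1CCC[C@]2(C)C(=O)O[C@H](C[C@@H](C)C3(OC)CC[C@]4(CC(=O)OC4)O3)[C@H]12 | intermediate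
29 | aldehyde ketal: 20-oxo analogue of 27 | O=C[C@@H]1CCC[C@]2(C)C(=O)O[C@H](C[C@@H](C)C3(OC)CC[C@]4(CC(=O)OC4)O3)[C@H]12 | intermediate
30 | lithium enolate of 29 | [Li+].[O-]C=C1CCC[C@]2(C)C(=O)O[C@H](C[C@@H](C)C3(OC)CC[C@]4(CC(=O)OC4)O3)[C@H]12 | intermediate
31 | enol silane: C10=C20–OSiMe3 analogue of 29 (E/Z mixture) | C[Si](C)(C)OC=C1CCC[C@]2(C)C(=O)O[C@H](C[C@@H](C)C3(OC)CC[C@]4(CC(=O)OC4)O3)[C@H]12 | intermediate
32 | oxocarbenium triflate (C9=O+ in the oxolane ring) | C[Si](C)(C)OC=C1CCC[C@]2(C)C(=O)O[C@H](C[C@@H](C)C3=[O+][C@@]4(CC(=O)OC4)CC3)[C@H]12.[O-]S(=O)(=O)C(F)(F)F | intermediate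
33 | pentacyclic aldehyde: (13R)-20-oxo-9α,13-epoxylabdane-19,6β:15,16-diolide | O=C[C@@]12CCC[C@]3(C)C(=O)O[C@H](C[C@@H](C)[C@]14CC[C@]1(CC(=O)OC1)O4)[C@H]23 | intermediate
34 | pentacyclic alcohol: 20-hydroxy analogue of 33 | OC[C@@]12CCC[C@]3(C)C(=O)O[C@H](C[C@@H](C)[C@]14CC[C@]1(CC(=O)OC1)O4)[C@H]23 | intermediate
35 | acetate lactone: (13R)-20-acetoxy-9α,13-epoxylabdane-19,6β:15,16-diolide | CC(=O)OC[C@@]12CCC[C@]3(C)C(=O)O[C@H](C[C@@H](C)[C@]14CC[C@]1(CC(=O)OC1)O4)[C@H]23 | intermediate
36 | lactol: (13R)-20-acetoxy-15-hydroxy-9α,13:15,16-diepoxylabdan-19,6β-olide (C15 epimers) | CC(=O)OC[C@@]12CCC[C@]3(C)C(=O)O[C@H](C[C@@H](C)[C@]14CC[C@]1(CC(O)OC1)O4)[C@H]23 | intermediate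
37 | anomeric mesylate of 36 | CC(=O)OC[C@@]12CCC[C@]3(C)C(=O)O[C@H](C[C@@H](C)[C@]14CC[C@]1(CC(OS(C)(=O)=O)OC1)O4)[C@H]23 | intermediate
38 | CNP0218619.1: (13R)-20-acetoxy-9α,13:15,16-diepoxylabd-14-en-19,6β-olide | CC(=O)OC[C@@]12CCC[C@]3(C)C(=O)O[C@H](C[C@@H](C)[C@]14CC[C@]1(C=COC1)O4)[C@H]23 | target

**Totals**
Total step count: 24.
Longest linear sequence: 20 steps (1 to 38 through steps 1, 2, 4–11 and 15–24).

**Steps most likely to fail**

Step 20. The risk is poor facial selectivity at C9 if the synclinal transition state competes with the antiperiplanar one; proton loss from the oxocarbenium ion would in addition scramble C8. The fallback reverses the order of the two bonds at C9 and sets out from 25. Buffered fluoride desilylation should give hydroxy lactone diol F1, and Dess–Martin oxidation the hydroxy aldehyde F2. Treatment with LiN(SiMe3)2 and Me3SiCl (two equivalents each) should give bis-silyl enol silane F3. Ph3PAuCl/AgOTf in CH2Cl2/MeOH should then form C9–C10 by a 6-exo-dig Conia-ene-type carbocyclisation of the enol silane onto the alkyne, with C10 set by the same ring A control; after methanolysis of both silyl groups this gives alkylidene aldehyde F4. Camphorsulfonic acid in CH2Cl2 closes the oxolane by Markovnikov addition of the C13 hydroxyl to C9, axially and anti to the axial formyl group, and the route is rejoined at 33.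

Step 10. The risk is poor facial selectivity of hydride delivery to C6 if reduction runs through the open-chain protonated ketone instead of the cyclic cation; partial loss of the silyl ether in acid is a second hazard. The fallback uses reagent control and sets out from 14. Corey–Bakshi–Shibata reduction with (S)-2-methyl-CBS-oxazaborolidine and catecholborane in toluene at −78 °C treats the ring carbon C5 as the large group and should give the (6R)-hydroxy ester F5. Brief treatment with CF3CO2H in CH2Cl2 then cleaves the tert-butyl ester, the hydroxy acid lactonises, and the route is rejoined at 16.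

Step 24. The risk is ionisation of the allylic C13–O bond with aromatisation to the furan, or β-elimination of the ring-opened hydroxy aldehyde under amine base. The fallback avoids sulfonate activation and sets out from 36. PhSSPh and Bu3P should give the phenylthio acetal F6, and m-CPBA with NaHCO3 at −78 °C the sulfoxide F7. Thermolysis in toluene with Et3N should expel benzenesulfenic acid by syn-elimination towards C14 and give the enol ether, rejoining the route at 38.

**Further compounds**
F1 | step 20 | hydroxy lactone diol: 20-hydroxy analogue of 25 | OC[C@@H]1CCC[C@]2(C)C(=O)O[C@H](C[C@@H](C)C#CC[C@@]3(O)CC(=O)OC3)[C@H]12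
F2 | step 20 | hydroxy aldehyde: 20-oxo analogue of 25 | O=C[C@@H]1CCC[C@]2(C)C(=O)O[C@H](C[C@@H](C)C#CC[C@@]3(O)CC(=O)OC3)[C@H]12
F3 | step 20 | bis-silyl enol silane: C10=C20–OSiMe3 and 13-OSiMe3 | C[Si](C)(C)OC=C1CCC[C@]2(C)C(=O)O[C@H](C[C@@H](C)C#CC[C@@]3(O[Si](C)(C)C)CC(=O)OC3)[C@H]12
F4 | step 20 | alkylidene aldehyde: ring B closed with C9=C11 and 13-hydroxy | O=C[C@@]12CCC[C@]3(C)C(=O)O[C@H](C[C@@H](C)C1=CC[C@@]1(O)CC(=O)OC1)[C@H]23
F5 | step 10 | (6R)-hydroxy ester: 6-hydroxy analogue of 14 | CC(C)(C)[Si](c1ccccc1)(c1ccccc1)OC[C@@H]1CCC[C@](C)(C(=O)OC(C)(C)C)[C@@H]1[C@H](O)C[C@@H](C)C#C[Si](C(C)C)(C(C)C)C(C)C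
F6 | step 24 | phenylthio acetal: 15-phenylsulfanyl analogue of 36 | CC(=O)OC[C@@]12CCC[C@]3(C)C(=O)O[C@H](C[C@@H](C)[C@]14CC[C@]1(CC(Sc5ccccc5)OC1)O4)[C@H]23
F7 | step 24 | sulfoxide: 15-phenylsulfinyl analogue of 36 | CC(=O)OC[C@@]12CCC[C@]3(C)C(=O)O[C@H](C[C@@H](C)[C@]14CC[C@]1(CC(S(=O)c5ccccc5)OC1)O4)[C@H]23
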